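Lactone numbering used below: O1, C2 (carbonyl), C3 (enol OH), C4 (4-hydroxyphenyl), C5 (quaternary, CO2Me). Enabling feature: ring oxygen O1 and the benzylic CH2 both sit on C5, and the cis C3=C4 double bond holds C5 next to the C2 carboxyl. This is the product pattern of a carboxy-arylation of a C5=CH2 alkene.
Key disconnection: the CH2–aryl bond and the C5–O1 bond are cut together, opening the furanone to the achiral acyclic diene acid 9 and the enantiopure arenediazonium salt 18. Re-forming both bonds in one copper-catalysed radical step also creates the quaternary stereocenter.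
Diene acid 9: C4–C5 bond by Stille coupling of enol triflate 7 (from crossed Claisen acylation of a benzyloxyacetate) with methyl 2-stannylacrylate 3, then tert-butyl ester cleavage.
Diazonium salt 18: ortho-prenylation of 4-bromophenol, Shi epoxidation and 5-exo epoxide opening build the (S)-dihydrofuran ring; Br is then exchanged for NH2 and N2+.
Ring order: dihydrofuran ring (step 9), then furanone ring (step 12); hydrogenolysis of the two benzyl ethers ends the route.

Key step: step 12

Assumption: the sense of induction of the copper/bis(oxazoline) catalyst on this new substrate cannot be assigned in advance. It is to be established on the first run. The epimer ratio of 20 reports this directly, because 18 is already enantiopure.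

Step 1
Reactants: 1 methyl propiolate; 2 tributyltin hydride
Product: 3 methyl 2-(tributylstannyl)prop-2-enoate
Conditions: Pd(PPh3)4 (2 mol%), THF, 0 °C to rt
Reagents that add atoms: none
Why: Palladium-catalysed syn-hydrostannation of a terminal alkynoate should place tin on the α-carbon and hydrogen on the β-carbon, the usual regiochemistry for propiolates.

Step 2
Reactants: 4 tert-butyl 2-(benzyloxy)acetate; 5 4-(benzyloxy)benzoyl chloride
Product: 6 tert-butyl 2-(benzyloxy)-3-[4-(benzyloxy)phenyl]-3-oxopropanoate (racemic)
Conditions: LiN(SiMe3)2 (2.1 equiv), THF, −78 °C; then 5, −78 to −40 °C; aq NH4Cl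
Reagents that add atoms: none
Why: Crossed Claisen-type C-acylation of the lithium ester enolate by the aroyl chloride; the second equivalent of base stores the more acidic β-keto ester as its enolate and so prevents double acylation.

Step 3
Reactants: 6 tert-butyl 2-(benzyloxy)-3-[4-(benzyloxy)phenyl]-3-oxopropanoate
Product: 7 tert-butyl (2E)-2-(benzyloxy)-3-[4-(benzyloxy)phenyl]-3-{[(trifluoromethyl)sulfonyl]oxy}prop-2-enoate (triflate cis to the ester)
Conditions: NaH, Et2O, 0 °C; then Tf2O, −78 to 0 °C
Reagents that add atoms: trifluoromethanesulfonic anhydride, O=S(=O)(OS(=O)(=O)C(F)(F)F)C(F)(F)F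
Why: O-sulfonylation of the sodium chelate of the β-keto ester, in which sodium bridges the enolate oxygen and the ester carbonyl, should fix the triflate cis to the ester (enol triflate formation under chelation control).

Step 4
Reactants: 7 the enol triflate; 3 methyl 2-(tributylstannyl)prop-2-enoate
Product: 8 1-tert-butyl 5-methyl (2E)-2-(benzyloxy)-3-[4-(benzyloxy)phenyl]-4-methylidenepent-2-enedioate (tert-butyl ester cis to the acrylate unit)
Conditions: Pd(PPh3)4 (5 mol%), CuCl, LiCl, DMSO, 60 °C
Reagents that add atoms: none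
Why: Stille coupling under copper-assisted conditions developed for hindered 1-substituted vinylstannanes and enol triflates; oxidative addition and reductive elimination keep the alkene geometry.

Step 5
Reactants: 8 the diene diester
Product: 9 (2E)-2-(benzyloxy)-3-[4-(benzyloxy)phenyl]-4-(methoxycarbonyl)penta-2,4-dienoic acid (carboxyl cis to the acrylate unit)
Conditions: CF3CO2H/CH2Cl2 (1:4), 0 °C; toluene azeotrope; used directly
Reagents that add atoms: none
Why: Acidolysis of the tert-butyl ester by alkyl–oxygen cleavage should spare the methyl ester and both benzyl ethers, and the two ester groups deactivate the diene towards protonation.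

Step 6
Reactants: 10 4-bromophenol; 11 1-bromo-3-methylbut-2-ene (prenyl bromide)
Product: 12 4-bromo-2-(3-methylbut-2-en-1-yl)phenol
Conditions: NaH, toluene, 0 °C to rt
Reagents that add atoms: none
Why: ortho-C-alkylation of a sodium phenoxide in a non-polar solvent, where the tight ion pair shields oxygen; the para position is blocked by bromine.

Step 7
Reactants: 12 4-bromo-2-(3-methylbut-2-en-1-yl)phenol
Product: 13 [4-bromo-2-(3-methylbut-2-en-1-yl)phenoxy](tert-butyl)dimethylsilane
Conditions: TBSCl, imidazole, DMF, rt
Reagents that add atoms: tert-butyldimethylsilyl chloride, CC(C)(C)[Si](C)(C)Cl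
Why: Standard silylation keeps a free phenoxide away from the oxidant of the next step.

Step 8
Reactants: 13 the silyl ether
Product: 14 {4-bromo-2-[[(2R)-3,3-dimethyloxiran-2-yl]methyl]phenoxy}(tert-butyl)dimethylsilane
Conditions: D-fructose-derived Shi ketone (30 mol%), Oxone (2KHSO5·KHSO4·K2SO4), K2CO3, Bu4NHSO4, MeCN/dimethoxymethane/aq Na2B4O7–Na2EDTA buffer, 0 °C
Reagents that add atoms: potassium peroxymonosulfate, OOS(=O)(=O)[O-].[K+]
Why: Shi asymmetric epoxidation of a trisubstituted alkene; the spiro transition state of the chiral dioxirane should deliver oxygen to the face that gives the (R)-epoxide.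

Step 9
Reactants: 14 the (R)-epoxide
Product: 16 2-[(2S)-5-bromo-2,3-dihydro-1-benzofuran-2-yl]propan-2-ol, via epoxy phenoxide 15 (not isolated)
Conditions: Bu4NF, THF, 0 °C to rt; aq NH4Cl
Reagents that add atoms: none
Why: Fluoride desilylation frees the phenoxide, which should open the epoxide 5-exo-tet at the secondary carbon with inversion, turning the (R)-epoxide into the (S)-dihydrobenzofuran while the epoxide oxygen becomes the tertiary alcohol.

Step 10
Reactants: 16 the bromo dihydrobenzofuran
Product: 17 2-[(2S)-5-amino-2,3-dihydro-1-benzofuran-2-yl]propan-2-ol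
Conditions: CuI (10 mol%), trans-4-hydroxy-L-proline (20 mol%), K2CO3, 28% aq NH3, DMSO, 60 °C, sealed tube
Reagents that add atoms: ammonia, N
Why: Ullmann-type copper-catalysed amination of an aryl bromide with aqueous ammonia tolerates the free tertiary alcohol and does not touch the stereocenter.

Step 11
Reactants: 17 the aniline
Product: 18 (2S)-2-(2-hydroxypropan-2-yl)-2,3-dihydro-1-benzofuran-5-diazonium tetrafluoroborate
Conditions: t-BuONO, 48% aq HBF4, EtOH, 0 °C; precipitation with Et2O
Reagents that add atoms: tert-butyl nitrite, CC(C)(C)ON=O; tetrafluoroboric acid, F[B-](F)(F)F.[H+]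
Why: Diazotisation of a para-alkoxy aniline with an alkyl nitrite in HBF4 should give an isolable arenediazonium tetrafluoroborate of the stable 4-alkoxy type.

Step 12
Reactants: 9 the diene acid; 18 the diazonium tetrafluoroborate
Product: 20 methyl (2R)-4-(benzyloxy)-3-[4-(benzyloxy)phenyl]-2-{[(2S)-2-(2-hydroxypropan-2-yl)-2,3-dihydro-1-benzofuran-5-yl]methyl}-5-oxo-2,5-dihydrofuran-2-carboxylate, via adduct radical 19 (not isolated)
Conditions: Cu(MeCN)4PF6 (10 mol%), t-Bu-BOX [2,2'-(propane-2,2-diyl)bis(4-tert-butyl-4,5-dihydro-1,3-oxazole)] (12 mol%, the enantiomer that gives 20), 2,6-di-tert-butylpyridine (1.5 equiv), EtOAc/MeCN, 0 °C to rt, slow addition of 18 (1.5 equiv)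
Reagents that add atoms: none
Why: Proposed new method: monovalent copper reduces 18 to the aryl radical, which adds to the only unsubstituted alkene carbon of 9 (the terminal CH2 of the 2-substituted acrylate, Meerwein regiochemistry); the resulting tertiary radical 19, stabilised by the ester and by allylic delocalisation into the benzyloxy-substituted double bond, is captured by the bis(oxazoline)-bound divalent copper carboxylate to give a trivalent copper alkyl that forms the C–O bond by reductive elimination and returns monovalent copper. The closest known reaction type is the copper/bis(oxazoline)-catalysed enantioselective radical oxy-arylation of 1,1-disubstituted alkenoic acids, ortho-vinylbenzoic acids included, with arenediazonium salts, together with classical Meerwein arylation of acrylates; new here is an acrylate-type alkene whose radical is α to an ester and not benzylic. The furanone ring closes in the 5-exo-trig sense: the carboxylate oxygen bonds to the internal carbon of the C=CH2 unit and the arylated CH2 stays exocyclic. The new quaternary stereocenter is set under catalyst control by the C2-symmetric tert-butyl bis(oxazoline) on copper during C–O bond formation, the (S)-center of 18 being too remote to interfere. The step needs regioselective radical addition, closure to the five-membered lactone and enantioface selection: the first is secured by the fully substituted, shielded benzyloxy/aryl double bond, the second by the cis placement of carboxyl and acrylate on that double bond (the same relationship as in an ortho-vinylbenzoic acid), and the third by the carboxylate being the ligand that ties the radical carbon to the chiral copper centre.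

Step 13
Reactants: 20 the dibenzyl-protected lactone
Product: 21 methyl (2R)-4-hydroxy-3-(4-hydroxyphenyl)-2-{[(2S)-2-(2-hydroxypropan-2-yl)-2,3-dihydro-1-benzofuran-5-yl]methyl}-5-oxo-2,5-dihydrofuran-2-carboxylate (target)
Conditions: H2 (1 atm), 10% Pd/C, EtOAc, rt
Reagents that add atoms: none
Why: Hydrogenolysis of the aryl and enol benzyl ethers over palladium on carbon should leave the tetrasubstituted conjugated alkene, the lactone, the methyl ester and both stereocenters untouched.

Compound list
1 | methyl propiolate | C#CC(=O)OC | starting material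
2 | tributyltin hydride | CCCC[SnH](CCCC)CCCC | starting material
3 | methyl 2-(tributylstannyl)prop-2-enoate | C=C(C(=O)OC)[Sn](CCCC)(CCCC)CCCC | intermediate
4 | tert-butyl 2-(benzyloxy)acetate | CC(C)(C)OC(=O)COCc1ccccc1 | starting material
5 | 4-(benzyloxy)benzoyl chloride | O=C(Cl)c1ccc(OCc2ccccc2)cc1 | starting material
6 | tert-butyl 2-(benzyloxy)-3-[4-(benzyloxy)phenyl]-3-oxopropanoate (racemic) | CC(C)(C)OC(=O)C(OCc1ccccc1)C(=O)c1ccc(OCc2ccccc2)cc1 | intermediate
7 | tert-butyl (2E)-2-(benzyloxy)-3-[4-(benzyloxy)phenyl]-3-{[(trifluoromethyl)sulfonyl]oxy}prop-2-enoate | CC(C)(C)OC(=O)/C(OCc1ccccc1)=C(\OS(=O)(=O)C(F)(F)F)c1ccc(OCc2ccccc2)cc1 | intermediate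
8 | 1-tert-butyl 5-methyl (2E)-2-(benzyloxy)-3-[4-(benzyloxy)phenyl]-4-methylidenepent-2-enedioate | CC(C)(C)OC(=O)/C(OCc1ccccc1)=C(\C(=C)C(=O)OC)c1ccc(OCc2ccccc2)cc1 | intermediate
9 | (2E)-2-(benzyloxy)-3-[4-(benzyloxy)phenyl]-4-(methoxycarbonyl)penta-2,4-dienoic acid | OC(=O)/C(OCc1ccccc1)=C(\C(=C)C(=O)OC)c1ccc(OCc2ccccc2)cc1 | intermediate
10 | 4-bromophenol | Oc1ccc(Br)cc1 | starting material
11 | 1-bromo-3-methylbut-2-ene | CC(C)=CCBr | starting material
12 | 4-bromo-2-(3-methylbut-2-en-1-yl)phenol | CC(C)=CCc1cc(Br)ccc1O | intermediate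
13 | [4-bromo-2-(3-methylbut-2-en-1-yl)phenoxy](tert-butyl)dimethylsilane | CC(C)=CCc1cc(Br)ccc1O[Si](C)(C)C(C)(C)C | intermediate
14 | {4-bromo-2-[[(2R)-3,3-dimethyloxiran-2-yl]methyl]phenoxy}(tert-butyl)dimethylsilane | CC1(C)O[C@@H]1Cc1cc(Br)ccc1O[Si](C)(C)C(C)(C)C | intermediate
15 | tetrabutylammonium 4-bromo-2-{[(2R)-3,3-dimethyloxiran-2-yl]methyl}phenoxide | CC1(C)O[C@@H]1Cc1cc(Br)ccc1[O-].CCCC[N+](CCCC)(CCCC)CCCC | intermediate (not isolated)
16 | 2-[(2S)-5-bromo-2,3-dihydro-1-benzofuran-2-yl]propan-2-ol | CC(C)(O)[C@@H]1Cc2cc(Br)ccc2O1 | intermediate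
17 | 2-[(2S)-5-amino-2,3-dihydro-1-benzofuran-2-yl]propan-2-ol | CC(C)(O)[C@@H]1Cc2cc(N)ccc2O1 | intermediate
18 | (2S)-2-(2-hydroxypropan-2-yl)-2,3-dihydro-1-benzofuran-5-diazonium tetrafluoroborate | CC(C)(O)[C@@H]1Cc2cc([N+]#N)ccc2O1.F[B-](F)(F)F | intermediate
19 | tertiary ester-stabilised allyl radical formed by aryl addition to the CH2 terminus of 9 | OC(=O)/C(OCc1ccccc1)=C(\[C](Cc1ccc2c(c1)C[C@@H](C(C)(C)O)O2)C(=O)OC)c1ccc(OCc2ccccc2)cc1 | intermediate (not isolated)
20 | methyl (2R)-4-(benzyloxy)-3-[4-(benzyloxy)phenyl]-2-{[(2S)-2-(2-hydroxypropan-2-yl)-2,3-dihydro-1-benzofuran-5-yl]methyl}-5-oxo-2,5-dihydrofuran-2-carboxylate | COC(=O)[C@]1(Cc2ccc3c(c2)C[C@@H](C(C)(C)O)O3)OC(=O)C(OCc2ccccc2)=C1c1ccc(OCc2ccccc2)cc1 | intermediate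
21 | methyl (2R)-4-hydroxy-3-(4-hydroxyphenyl)-2-{[(2S)-2-(2-hydroxypropan-2-yl)-2,3-dihydro-1-benzofuran-5-yl]methyl}-5-oxo-2,5-dihydrofuran-2-carboxylate | COC(=O)[C@]1(Cc2ccc3c(c2)C[C@@H](C(C)(C)O)O3)OC(=O)C(O)=C1c1ccc(O)cc1 | target

Total step count: 13.
Longest linear sequence: 8 steps (steps 6 to 13, from 4-bromophenol).

Steps most likely to fail

Step 12 (the step that carries the new-method label). Capture of the ester-stabilised tertiary radical by the copper carboxylate may be slow or poorly face-selective, so that radical reduction, dimerisation or weak enantioface control takes over. The fallback uses known chemistry, sets out from 9 and 18 and returns at 20. Acid 9 and salt 18 would be combined under classical Meerwein conditions (CuCl2 (20 mol%), LiCl, acetone/H2O, 0 °C to rt). Chlorine-atom transfer from divalent copper chloride to the adduct radical should give (2E)-2-(benzyloxy)-3-[4-(benzyloxy)phenyl]-4-chloro-5-[(2S)-2-(2-hydroxypropan-2-yl)-2,3-dihydro-1-benzofuran-5-yl]-4-(methoxycarbonyl)pent-2-enoic acid F1 as both epimers at the chlorinated carbon. NaHCO3 in DMF (rt to 40 °C) would then close the furanone by internal displacement of the tertiary allylic chloride by the carboxylate. This should give 20 together with its epimer at the lactone carbon, methyl (2S)-4-(benzyloxy)-3-[4-(benzyloxy)phenyl]-2-{[(2S)-2-(2-hydroxypropan-2-yl)-2,3-dihydro-1-benzofuran-5-yl]methyl}-5-oxo-2,5-dihydrofuran-2-carboxylate F2. The two would be separated by preparative HPLC on a chiral stationary phase, and 20 carried into step 13.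

Step 4. Transmetalation of the α-stannyl acrylate onto a tetrasubstituted vinyl palladium centre may be too slow, so that protodestannylation and homocoupling consume the partners. The fallback sets out from 7 and returns at 8, and builds the acrylate unit from an alkyne. Sonogashira coupling of 7 with trimethylsilylacetylene (PdCl2(PPh3)2, CuI, i-Pr2NH, THF, rt) should give tert-butyl (2E)-2-(benzyloxy)-3-[4-(benzyloxy)phenyl]-5-(trimethylsilyl)pent-2-en-4-ynoate F3. K2CO3 in MeOH (0 °C) would remove the silyl group to give tert-butyl (2Z)-2-(benzyloxy)-3-[4-(benzyloxy)phenyl]pent-2-en-4-ynoate F4. Branch-selective methoxycarbonylation of the terminal alkyne (Pd(OAc)2, 2-(diphenylphosphino)pyridine, MeSO3H cat., CO 20 bar, MeOH, 50 °C) would then give 8 with the double-bond geometry unchanged.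

Step 6. O-alkylation and double alkylation may compete with the direct ortho-C-prenylation and make the separation impractical. The fallback sets out from 10 and returns at 12. O-allylation of 10 (allyl bromide, K2CO3, acetone, reflux) should give 1-bromo-4-(prop-2-en-1-yloxy)benzene F5. Aromatic Claisen rearrangement (N,N-diethylaniline, 200 °C) would give 4-bromo-2-(prop-2-en-1-yl)phenol F6. Cross-metathesis with excess 2-methylbut-2-ene (second-generation Grubbs catalyst RuCl2(=CHPh)(PCy3)(H2IMes), CH2Cl2, 40 °C) would convert the allyl group into the prenyl group of 12.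

Further compounds
F1 | step 12 | (2E)-2-(benzyloxy)-3-[4-(benzyloxy)phenyl]-4-chloro-5-[(2S)-2-(2-hydroxypropan-2-yl)-2,3-dihydro-1-benzofuran-5-yl]-4-(methoxycarbonyl)pent-2-enoic acid (both epimers at the chlorinated carbon) | OC(=O)/C(OCc1ccccc1)=C(\C(Cl)(Cc1ccc2c(c1)C[C@@H](C(C)(C)O)O2)C(=O)OC)c1ccc(OCc2ccccc2)cc1
F2 | step 12 | methyl (2S)-4-(benzyloxy)-3-[4-(benzyloxy)phenyl]-2-{[(2S)-2-(2-hydroxypropan-2-yl)-2,3-dihydro-1-benzofuran-5-yl]methyl}-5-oxo-2,5-dihydrofuran-2-carboxylate | COC(=O)[C@@]1(Cc2ccc3c(c2)C[C@@H](C(C)(C)O)O3)OC(=O)C(OCc2ccccc2)=C1c1ccc(OCc2ccccc2)cc1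
F3 | step 4 | tert-butyl (2E)-2-(benzyloxy)-3-[4-(benzyloxy)phenyl]-5-(trimethylsilyl)pent-2-en-4-ynoate | CC(C)(C)OC(=O)/C(OCc1ccccc1)=C(\C#C[Si](C)(C)C)c1ccc(OCc2ccccc2)cc1
F4 | step 4 | tert-butyl (2Z)-2-(benzyloxy)-3-[4-(benzyloxy)phenyl]pent-2-en-4-ynoate | CC(C)(C)OC(=O)/C(OCc1ccccc1)=C(\C#C)c1ccc(OCc2ccccc2)cc1
F5 | step 6 | 1-bromo-4-(prop-2-en-1-yloxy)benzene | C=CCOc1ccc(Br)cc1
F6 | step 6 | 4-bromo-2-(prop-2-en-1-yl)phenol | C=CCc1cc(Br)ccc1O
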